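**Plan**

1. Cuts: C11=C12 and C11'=C12' (carotenoid numbering), two Wittig olefinations on a C10 triene bis-phosphonium salt, give two C15 dienals. In ring A the oxolane ring C6–O–C3–C2–C1 is traced back to the 1,2-dioxane ring C6–O–O–C3–C2–C1 of a 2,3-dioxabicyclo[2.2.2]octane, contracted by loss of one oxygen.
2. Enabling feature: C3 and C6 are 1,4-cis oxygenated carbons of the cyclohexane. C6 is tertiary, conjugated to the side-chain diene and flanked by C1 and C5, which carry no hydrogen, so an activated C6–O bond can ionise and be re-closed only by the C3 oxygen on the same face. Ring B has the same cis C3–O/C6–O pattern, so one endoperoxide, from singlet-oxygen [4+2] addition to the C3=C4–C5=C6 diene of a safranal-derived tetraene ester, serves both end groups.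
3. Forward: C15 chain by Horner–Wadsworth–Emmons olefination; [4+2] closes the dioxabicyclooctene; resolution. Ring A: epoxidation, PPh3 ring contraction, hydride opening. Ring B: O–O reduction, oxymercuration. Both are oxidised to dienals and joined to the C10 unit, ring A first, ring B last.
4. Stereochemistry: C3/C6 cis from the suprafacial [4+2]; absolute configuration from one chromatographic resolution of the endoperoxide; C5 of ring A from epoxidation on the peroxide face; C5' of ring B from hydroxyl-directed anti oxymercuration; E double bonds from the olefinations and a final thermal isomerisation.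

Key step: step 5

Remark: carotenoid numbering is used for ring and chain positions; the target is read as (3R,5R,6S,3'R,5'S,6'S), so ring A has the 5-OH on the face of the 3,6-oxygen bridge and ring B has the 5'-OH trans to the cis-related 3'- and 6'-OH; compounds 1, 2 and 16 are taken as purchased.

**Route**

Step 1
Reactants: 1 safranal; 2 triethyl 3-methyl-4-phosphonocrotonate
Product: 3 ethyl (2E,4E)-3-methyl-5-(2,6,6-trimethylcyclohexa-1,3-dien-1-yl)penta-2,4-dienoate
Conditions: NaH, THF, 0 °C to rt
Reagents that add atoms: none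
Why: Horner–Wadsworth–Emmons olefination of the hindered enal with the stabilised C5 phosphonate anion should give the new C7=C8 bond E, and the minor 2Z isomer is removed by chromatography.

Step 2
Reactants: 3 ethyl (2E,4E)-3-methyl-5-(2,6,6-trimethylcyclohexa-1,3-dien-1-yl)penta-2,4-dienoate
Product: 4 racemic ethyl (2E,4E)-3-methyl-5-(6,7,7-trimethyl-2,3-dioxabicyclo[2.2.2]oct-5-en-1-yl)penta-2,4-dienoate
Conditions: O2, tetraphenylporphyrin (cat.), visible light, CH2Cl2, 0 °C
Reagents that add atoms: oxygen, O=O
Why: Singlet-oxygen [4+2] cycloaddition should take the s-cis-locked, alkyl-substituted ring diene in preference to the ester-deactivated acyclic diene, and the suprafacial addition sets the C3–O and C6–O bonds cis (racemic).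

Step 3
Reactants: 4 racemic endoperoxide ester
Product: 5 ethyl (2E,4E)-3-methyl-5-[(1S,4R)-6,7,7-trimethyl-2,3-dioxabicyclo[2.2.2]oct-5-en-1-yl]penta-2,4-dienoate
Conditions: preparative HPLC on cellulose tris(3,5-dimethylphenylcarbamate), hexane/2-propanol, rt
Reagents that add atoms: none
Why: Chromatographic resolution of a neutral, UV-active ester on a polysaccharide chiral phase; the (1S,4R) enantiomer is identified by Kornblum–DeLaMare rearrangement of an aliquot (Et3N) to ethyl (2E)-abscisate and chiroptical comparison with the ester made from natural (S)-abscisic acid, and this one resolution supplies both end groups.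

Step 4
Reactants: 5 (1S,4R)-endoperoxide ester
Product: 6 ethyl (2E,4E)-3-methyl-5-[(1S,2R,4R,5R)-2,8,8-trimethyl-3,6,7-trioxatricyclo[3.2.2.0(2,4)]non-1-yl]penta-2,4-dienoate
Conditions: mCPBA, NaHCO3, CH2Cl2, 0 °C
Reagents that add atoms: mCPBA, OOC(=O)c1cccc(Cl)c1
Why: Peracid epoxidation of the trisubstituted ring alkene, the most electron-rich C=C, should occur on the face of the peroxide bridge because the other face is blocked by the methyl group of the gem-dimethyl carbon next to C6, which puts the C5 oxygen syn to the peroxide.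

Step 5
Reactants: 6 epoxy endoperoxide ester
Product: 8 ethyl (2E,4E)-3-methyl-5-[(1S,2R,4R,5R)-2,7,7-trimethyl-3,8-dioxatricyclo[3.2.1.0(2,4)]oct-1-yl]penta-2,4-dienoate, via dioxaphosphorane 7 (not isolated)
Conditions: PPh3, MeCN, 0 °C to rt
Reagents that add atoms: none
Why: Proposed new method: PPh3 attacks the less hindered peroxide oxygen (the one on C3), the O–O bond breaks and the betaine closes to the seven-membered dioxaphosphorane 7; its C6–O bond, at a tertiary carbon conjugated to the side-chain diene and flanked by C1 and C5 that bear no hydrogen, ionises, Ph3P=O leaves from the C3 oxygen, and this oxygen recombines with C6. The closest known reaction type is the deoxygenation of dialkyl peroxides and monocyclic 1,2-dioxanes to ethers and tetrahydrofurans by tertiary phosphines (and the related cyclodehydration of 1,4-diols through dioxaphosphoranes), where the C–O bond forms by SN2 inversion; a bridged endoperoxide cannot invert, so the step is asked to run through the ion pair with retention, which has not been shown for this substrate class. Ring change: the six-membered 1,2-dioxane C6–O–O–C3–C2–C1 expands to the phosphorane and contracts to the oxolane C6–O–C3–C2–C1; the C3–O–C6 bond closes by a transannular 5-exo-tet attack on the ion-paired C6 and completes the 7-oxabicyclo[2.2.1]heptane. No new stereocentre arises: the C3–O bond is never broken, C6 is re-bonded on its original face because the C3 oxygen is held on that face by the carbocycle, and the C4–C5 epoxide is a spectator. The selectivity needed is ionisation at C6 in preference to elimination of the C3 alkoxyphosphonium towards C2; it is secured by the stabilised C6 cation, which has no β-hydrogen on C1 or C5 to lose, by the polar solvent and by the low temperature.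

Step 6
Reactants: 8 epoxy ether ester
Product: 9 (2E,4E)-5-[(1S,2R,4R)-2-hydroxy-2,6,6-trimethyl-7-oxabicyclo[2.2.1]heptan-1-yl]-3-methylpenta-2,4-dien-1-ol
Conditions: LiEt3BH (excess), THF, 0 °C to rt
Reagents that add atoms: none
Why: LiEt3BH reduces the ester to the allylic alcohol and opens the epoxide by SN2 attack of hydride on the less substituted C4 from the endo face, anti to the epoxide oxygen, so the C5–O bond is kept and the tertiary 5-OH stays on the face of the oxygen bridge.

Step 7
Reactants: 9 ring A dienol
Product: 10 (2E,4E)-5-[(1S,2R,4R)-2-hydroxy-2,6,6-trimethyl-7-oxabicyclo[2.2.1]heptan-1-yl]-3-methylpenta-2,4-dienal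
Conditions: MnO2, CH2Cl2, rt
Reagents that add atoms: none
Why: MnO2 oxidises only the primary allylic alcohol, and the tertiary alcohol and the ether are inert.

Step 8
Reactants: 5 (1S,4R)-endoperoxide ester
Product: 11 ethyl (2E,4E)-5-[(1S,4R)-1,4-dihydroxy-2,6,6-trimethylcyclohex-2-en-1-yl]-3-methylpenta-2,4-dienoate
Conditions: thiourea, MeOH, rt
Reagents that add atoms: none
Why: Thiourea reduces the O–O bond of bicyclic endoperoxides to the cis-1,4-diol without breaking a C–O bond, so C3 and C6 keep their configuration and the dienoate is untouched.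

Step 9
Reactants: 11 cis-diol ester
Product: 13 ethyl (2E,4E)-3-methyl-5-[(1S,2S,4R)-1,2,4-trihydroxy-2,6,6-trimethylcyclohexyl]penta-2,4-dienoate, via organomercurial acetate 12 (not isolated)
Conditions: Hg(OAc)2, THF/H2O, rt; then NaBH4, aq. NaOH, 0 °C
Reagents that add atoms: water, O
Why: Oxymercuration–demercuration: mercury should be delivered to the alkene face that carries the two allylic hydroxyls (hydroxyl coordination, the other face being shielded by the C6 side chain), water opens the mercurinium ion anti at the tertiary C5 so that the new 5-OH is trans to both hydroxyls, and NaBH4 replaces mercury on C4 by hydrogen.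

Step 10
Reactants: 13 triol ester
Product: 14 (1S,2S,4R)-1-[(1E,3E)-5-hydroxy-3-methylpenta-1,3-dien-1-yl]-2,6,6-trimethylcyclohexane-1,2,4-triol
Conditions: DIBAL-H (excess), CH2Cl2, −78 to 0 °C; aq. sodium potassium tartrate
Reagents that add atoms: none
Why: DIBAL-H reduces the conjugated ester 1,2 to the primary allylic alcohol, and the free hydroxyls only consume reagent as aluminium alkoxides.

Step 11
Reactants: 14 ring B tetraol
Product: 15 (2E,4E)-3-methyl-5-[(1S,2S,4R)-1,2,4-trihydroxy-2,6,6-trimethylcyclohexyl]penta-2,4-dienal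
Conditions: MnO2, EtOAc, rt
Reagents that add atoms: none
Why: MnO2 oxidises only the primary allylic alcohol, since the secondary 3-OH is not allylic and the tertiary alcohols cannot be oxidised.

Step 12
Reactants: 16 (2E,4E,6E)-2,7-dimethylocta-2,4,6-trienedial
Product: 17 (2E,4E,6E)-2,7-dimethylocta-2,4,6-triene-1,8-diol
Conditions: NaBH4, MeOH/CH2Cl2, 0 °C
Reagents that add atoms: none
Why: NaBH4 reduces both enal carbonyls 1,2 to the bis-allylic diol without touching the triene.

Step 13
Reactants: 17 C10 diol
Product: 18 [(2E,4E,6E)-2,7-dimethylocta-2,4,6-triene-1,8-diyl]bis(triphenylphosphonium) dibromide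
Conditions: PPh3·HBr, MeOH, rt
Reagents that add atoms: triphenylphosphine hydrobromide, [Br-].[PH+](c1ccccc1)(c1ccccc1)c1ccccc1
Why: The protonated allylic alcohols are displaced by PPh3 at the primary termini through the triene-stabilised cation, the standard preparation of polyenyl phosphonium salts, and the conjugated all-E triene is kept.

Step 14
Reactants: 10 ring A dienal; 18 C10 bis-phosphonium salt (excess)
Product: 19 [(2E,4E,6E,8E,10E,12E)-13-[(1S,2R,4R)-2-hydroxy-2,6,6-trimethyl-7-oxabicyclo[2.2.1]heptan-1-yl]-2,7,11-trimethyltrideca-2,4,6,8,10,12-hexaen-1-yl](triphenyl)phosphonium bromide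
Conditions: NaOMe (1 equiv.), CH2Cl2/MeOH, 0 °C to rt
Reagents that add atoms: none
Why: Wittig olefination: one equivalent of base turns the bis-salt into its mono-ylide, a delocalised species that is deprotonated a second time only reluctantly, which forms C11=C12 with 10 while the excess of 18 suppresses double reaction; the new bond may form as an E/Z mixture that is carried on (all-E form drawn).

Step 15
Reactants: 19 C25 phosphonium bromide; 15 ring B dienal
Product: 20 (3R,5R,6S,3'R,5'S,6'S)-3,6-epoxy-5,6,5',6'-tetrahydro-β,β-carotene-5,3',5',6'-tetrol (CNP0261804.1)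
Conditions: NaOMe, CH2Cl2/MeOH, 0 °C to rt; then EtOAc, reflux, argon, dark, base-washed glassware
Reagents that add atoms: none
Why: The second Wittig olefination forms C11'=C12' in the presence of the free hydroxyls, heating should convert the hindered Z double bonds at C11 and C11' into the all-E polyene, and no stereocentre is touched.

**Compound list**

1 | safranal (2,6,6-trimethylcyclohexa-1,3-diene-1-carbaldehyde) | CC1=C(C=O)C(C)(C)CC=C1 | starting material
2 | triethyl 3-methyl-4-phosphonocrotonate (ethyl (2E)-4-(diethoxyphosphoryl)-3-methylbut-2-enoate) | CCOC(=O)/C=C(C)/CP(=O)(OCC)OCC | starting material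
3 | ethyl (2E,4E)-3-methyl-5-(2,6,6-trimethylcyclohexa-1,3-dien-1-yl)penta-2,4-dienoate | CCOC(=O)/C=C(C)/C=C/C1=C(C)C=CCC1(C)C | intermediate
4 | racemic ethyl (2E,4E)-3-methyl-5-(6,7,7-trimethyl-2,3-dioxabicyclo[2.2.2]oct-5-en-1-yl)penta-2,4-dienoate (1:1 mixture of the (1S,4R) and (1R,4S) forms; the bridge fixes the relative configuration) | CCOC(=O)/C=C(C)/C=C/C12OOC(CC1(C)C)C=C2C | intermediate
5 | ethyl (2E,4E)-3-methyl-5-[(1S,4R)-6,7,7-trimethyl-2,3-dioxabicyclo[2.2.2]oct-5-en-1-yl]penta-2,4-dienoate | CCOC(=O)/C=C(C)/C=C/[C@]12OO[C@H](CC1(C)C)C=C2C | intermediate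
6 | ethyl (2E,4E)-3-methyl-5-[(1S,2R,4R,5R)-2,8,8-trimethyl-3,6,7-trioxatricyclo[3.2.2.0(2,4)]non-1-yl]penta-2,4-dienoate (epoxide oxygen syn to the peroxide bridge) | CCOC(=O)/C=C(C)/C=C/[C@]12OO[C@H](CC1(C)C)[C@H]3O[C@@]23C | intermediate
7 | pentacoordinate dioxaphosphorane from insertion of PPh3 into the O–O bond of 6 (O–PPh3–O bridge between C3 and C6, other centres as in 6; formed in the flask, not isolated) | CCOC(=O)/C=C(C)/C=C/[C@]12OP(c3ccccc3)(c3ccccc3)(c3ccccc3)O[C@H](CC1(C)C)[C@H]3O[C@@]23C | intermediate
8 | ethyl (2E,4E)-3-methyl-5-[(1S,2R,4R,5R)-2,7,7-trimethyl-3,8-dioxatricyclo[3.2.1.0(2,4)]oct-1-yl]penta-2,4-dienoate (epoxide exo, syn to the oxygen bridge) | CCOC(=O)/C=C(C)/C=C/[C@]12O[C@H](CC1(C)C)[C@H]3O[C@@]23C | intermediate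
9 | (2E,4E)-5-[(1S,2R,4R)-2-hydroxy-2,6,6-trimethyl-7-oxabicyclo[2.2.1]heptan-1-yl]-3-methylpenta-2,4-dien-1-ol | OC/C=C(C)/C=C/[C@]12O[C@H](CC1(C)C)C[C@@]2(C)O | intermediate
10 | (2E,4E)-5-[(1S,2R,4R)-2-hydroxy-2,6,6-trimethyl-7-oxabicyclo[2.2.1]heptan-1-yl]-3-methylpenta-2,4-dienal | O=C/C=C(C)/C=C/[C@]12O[C@H](CC1(C)C)C[C@@]2(C)O | intermediate
11 | ethyl (2E,4E)-5-[(1S,4R)-1,4-dihydroxy-2,6,6-trimethylcyclohex-2-en-1-yl]-3-methylpenta-2,4-dienoate | CCOC(=O)/C=C(C)/C=C/[C@]1(O)C(C)(C)C[C@@H](O)C=C1C | intermediate
12 | organomercurial acetate: adduct of 11 with HgOAc on the former alkene CH (cis to the 1- and 4-hydroxyls) and the new tertiary hydroxyl trans to them (formed in the flask, not isolated) | CCOC(=O)/C=C(C)/C=C/[C@]1(O)C(C)(C)C[C@@H](O)[C@@H]([Hg]OC(C)=O)[C@]1(C)O | intermediate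
13 | ethyl (2E,4E)-3-methyl-5-[(1S,2S,4R)-1,2,4-trihydroxy-2,6,6-trimethylcyclohexyl]penta-2,4-dienoate | CCOC(=O)/C=C(C)/C=C/[C@]1(O)C(C)(C)C[C@@H](O)C[C@]1(C)O | intermediate
14 | (1S,2S,4R)-1-[(1E,3E)-5-hydroxy-3-methylpenta-1,3-dien-1-yl]-2,6,6-trimethylcyclohexane-1,2,4-triol | OC/C=C(C)/C=C/[C@]1(O)C(C)(C)C[C@@H](O)C[C@]1(C)O | intermediate
15 | (2E,4E)-3-methyl-5-[(1S,2S,4R)-1,2,4-trihydroxy-2,6,6-trimethylcyclohexyl]penta-2,4-dienal | O=C/C=C(C)/C=C/[C@]1(O)C(C)(C)C[C@@H](O)C[C@]1(C)O | intermediate
16 | (2E,4E,6E)-2,7-dimethylocta-2,4,6-trienedial | O=C/C(C)=C/C=C/C=C(C)/C=O | starting material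
17 | (2E,4E,6E)-2,7-dimethylocta-2,4,6-triene-1,8-diol | OC/C(C)=C/C=C/C=C(C)/CO | intermediate
18 | [(2E,4E,6E)-2,7-dimethylocta-2,4,6-triene-1,8-diyl]bis(triphenylphosphonium) dibromide | [Br-].[Br-].C(/C(C)=C/C=C/C=C(C)/C[P+](c1ccccc1)(c1ccccc1)c1ccccc1)[P+](c1ccccc1)(c1ccccc1)c1ccccc1 | intermediate
19 | [(2E,4E,6E,8E,10E,12E)-13-[(1S,2R,4R)-2-hydroxy-2,6,6-trimethyl-7-oxabicyclo[2.2.1]heptan-1-yl]-2,7,11-trimethyltrideca-2,4,6,8,10,12-hexaen-1-yl](triphenyl)phosphonium bromide | [Br-].C(/C(C)=C/C=C/C=C(C)/C=C/C=C(C)/C=C/[C@]12O[C@H](CC1(C)C)C[C@@]2(C)O)[P+](c1ccccc1)(c1ccccc1)c1ccccc1 | intermediate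
20 | (3R,5R,6S,3'R,5'S,6'S)-3,6-epoxy-5,6,5',6'-tetrahydro-β,β-carotene-5,3',5',6'-tetrol (CNP0261804.1) | CC(/C=C/C=C(C)/C=C/[C@]12O[C@H](CC1(C)C)C[C@@]2(C)O)=C\C=C\C=C(C)\C=C\C=C(C)\C=C\[C@]1(O)C(C)(C)C[C@@H](O)C[C@]1(C)O | target

**Count and risks**

Total step count: 15. Longest linear sequence: 9 steps (steps 1 to 7, then 14 and 15).

Steps most likely to fail:

Step 5 (ring contraction). The alkoxyphosphonium intermediate may collapse by elimination towards C2 to a ring-opened allylic alcohol, or ionisation at C6 may be too slow because the ester-terminated diene stabilises the cation only moderately. The fallback sets out from 6 and returns at 9. Reduction of 6 with LiAlH4 (THF, 0 °C to rt) cleaves the O–O bond, opens the epoxide at C4 and reduces the ester, and should give the all-cis tetraol (1S,2R,4R)-1-[(1E,3E)-5-hydroxy-3-methylpenta-1,3-dien-1-yl]-2,6,6-trimethylcyclohexane-1,2,4-triol F1. A trace of acid (PPTS, CH2Cl2, 0 °C) then ionises the tertiary allylic C6–OH, and the cis 3-OH closes the 3,6-ether. This is the acid-induced closure of 3,5,6-triols to 3,6-epoxides known in the carotenoid series, and it gives 9.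

Step 4 (epoxidation of the endoperoxide). Facial selectivity may be poor, since the electrostatic preference of dioxabicyclooctenes for attack anti to the O–O bridge may outweigh the steric shielding by the bridge methyl; the dienoate may also be over-oxidised. The fallback sets out from 11 (made in step 8) and returns at 9. Epoxidation of 11 with VO(acac)2/t-BuOOH (CH2Cl2, 0 °C) is directed by both allylic hydroxyls to their own face and should give the all-cis epoxy diol ethyl (2E,4E)-5-[(1R,2S,5R,6R)-2,5-dihydroxy-1,3,3-trimethyl-7-oxabicyclo[4.1.0]heptan-2-yl]-3-methylpenta-2,4-dienoate F2. LiAlH4 opens the epoxide at C4 and reduces the ester to give the tetraol F1 of the preceding fallback, which is closed with PPTS to 9.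

Step 9 (oxymercuration). Mercuration may occur on the face away from the hydroxyls or at the dienoate, and the acetic acid set free may ionise the tertiary allylic hydroxyl.

Further compounds
F1 | step 5 | (1S,2R,4R)-1-[(1E,3E)-5-hydroxy-3-methylpenta-1,3-dien-1-yl]-2,6,6-trimethylcyclohexane-1,2,4-triol | OC/C=C(C)/C=C/[C@]1(O)C(C)(C)C[C@@H](O)C[C@@]1(C)O
F2 | step 4 | ethyl (2E,4E)-5-[(1R,2S,5R,6R)-2,5-dihydroxy-1,3,3-trimethyl-7-oxabicyclo[4.1.0]heptan-2-yl]-3-methylpenta-2,4-dienoate | CCOC(=O)/C=C(C)/C=C/[C@]1(O)C(C)(C)C[C@@H](O)[C@H]2O[C@@]12C
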